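**Retrosynthetic overview** (Ca = quaternary oxolane carbon, Cb = oxolane CH, Cc = lactone quaternary carbon)
1. The central ketone is unmasked last from a 2,2-dialkyl-1,3-dithiane; the dithiane carbon is the C=O carbon.
2. Key step: 1,3-dithiane serves as a carbonyl dianion (acyl anion umpolung) joined in one flask to two electrophilic carbons, the CH2 of a 2,2-disubstituted epoxide and the CH2 of an allylic bromide.
3. Ring order: the first C–C bond frees a tertiary alkoxide that closes the oxolane (5-exo on the neighbouring trisubstituted epoxide, inversion at Cb); the γ-lactone closes last on acidification; the furan is bought preformed.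
4. The bis-epoxide comes from an (E)-keto ester by catalytic asymmetric Corey–Chaykovsky epoxidation (Ca) and Shi epoxidation (Cb, Cc); the keto ester comes from a Johnson–Claisen rearrangement.
5. The allylic bromide comes from SN2' opening of isoprene monoxide by 3-furylmethyl Grignard reagent.

Assumption: the (R)-binaphthoxide antipode of LaLi3(binaphthoxide)3 is taken to be the one that gives the (R)-epoxide from this alkyl methyl ketone; if the facial sense is the reverse, the (S) antipode is used and nothing else changes.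

**Route**

Step 1
Reactants: 1 furan-3-ylmethanol
Product: 2 3-(chloromethyl)furan
Conditions: SOCl2 (1.1 eq), pyridine (1.2 eq), Et2O, 0 °C, 1 h; used crude at once
Reagents that add atoms: thionyl chloride O=S(Cl)Cl
Why: Chlorodehydroxylation of a primary furylmethyl alcohol through its chlorosulfite, buffered by pyridine so the acid-sensitive furan survives; no stereocentre is involved.

Step 2
Reactants: 2 3-(chloromethyl)furan; 3 2-methyl-2-vinyloxirane (isoprene monoxide, racemic)
Product: 5 (E)-5-(furan-3-yl)-2-methylpent-2-en-1-ol, via furylmethyl Grignard 4 (not isolated)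
Conditions: Mg, THF, 0 °C; then 3, CuI (10 mol %), THF, −40 → 0 °C; aq NH4Cl
Reagents that add atoms: none
Why: Copper-catalysed anti SN2' opening of a vinyl oxirane by a Grignard reagent puts the furylmethyl carbon on the vinyl terminus and gives the 2-methylallylic alcohol with E geometry favoured (the minor Z isomer is removed on AgNO3-impregnated silica).

Step 3
Reactants: 5 (E)-5-(furan-3-yl)-2-methylpent-2-en-1-ol
Product: 6 3-[(E)-5-bromo-4-methylpent-3-en-1-yl]furan
Conditions: CBr4, PPh3, CH2Cl2, 0 °C, 30 min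
Reagents that add atoms: tetrabromomethane BrC(Br)(Br)Br
Why: Appel bromination of a primary allylic alcohol is an SN2 displacement on the alkoxyphosphonium salt under neutral conditions, so no allylic transposition, E/Z scrambling or furan damage is expected.

Step 4
Reactants: 7 2-(2-bromoethyl)-2-methyl-1,3-dioxolane; 8 methacrolein
Product: 10 rac-2-methyl-5-(2-methyl-1,3-dioxolan-2-yl)pent-1-en-3-ol, via ketal Grignard 9 (not isolated)
Conditions: Mg, THF, ≤30 °C; then 8, THF, −78 °C; aq NH4Cl
Reagents that add atoms: none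
Why: Grignard 1,2-addition to an enal gives the secondary 2-methylallylic alcohol needed for the sigmatropic step; the carbinol centre is left racemic because step 5 destroys it.

Step 5
Reactants: 10 rac-2-methyl-5-(2-methyl-1,3-dioxolan-2-yl)pent-1-en-3-ol; 11 triethyl orthoacetate
Product: 14 ethyl (E)-4-methyl-8-oxonon-4-enoate, via ketene acetal 12 (not isolated), via ketal ester 13 (not isolated)
Conditions: 11 (5 eq), EtCO2H (cat.), 140 °C, EtOH distilled off; then 1 M HCl/THF, 23 °C
Reagents that add atoms: water O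
Why: Johnson–Claisen rearrangement through a chair transition state with the carbinol substituent equatorial gives the trisubstituted alkene with >95:5 E selectivity, and the acidic work-up unmasks the methyl ketone.

Step 6
Reactants: 14 ethyl (E)-4-methyl-8-oxonon-4-enoate
Product: 15 ethyl (E)-4-methyl-7-[(2R)-2-methyloxiran-2-yl]hept-4-enoate
Conditions: Me3S(O)I, NaH, THF (ylide preformed, 1.2 eq); LaLi3[(R)-binaphthoxide]3 (5 mol %), [2,4,6-(MeO)3C6H2]3P=O (5 mol %), MS 5 Å, THF, 23 °C
Reagents that add atoms: trimethylsulfoxonium iodide C[S+](C)(C)=O.[I-]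
Why: Catalytic asymmetric Corey–Chaykovsky epoxidation, in which the heterobimetallic binaphthoxide complex binds both the methyl ketone and the sulfoxonium ylide and delivers CH2 to one carbonyl face, sets the (R) quaternary centre that becomes Ca (no later step breaks a bond at it).

Step 7
Reactants: 15 ethyl (E)-4-methyl-7-[(2R)-2-methyloxiran-2-yl]hept-4-enoate
Product: 16 ethyl 3-[(2S,3S)-2-methyl-3-{2-[(2R)-2-methyloxiran-2-yl]ethyl}oxiran-2-yl]propanoate
Conditions: ent-Shi ketone (L-fructose-derived, 30 mol %), KHSO5 (as the triple salt 2KHSO5·KHSO4·K2SO4), K2CO3, Bu4NHSO4, MeCN/CH2(OMe)2/aq Na2B4O7 buffer (pH 10.5), 0 °C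
Reagents that add atoms: potassium peroxymonosulfate [K+].[O-]S(=O)(=O)OO
Why: Shi asymmetric epoxidation (chiral dioxirane, spiro transition state) is highly face-selective for E-trisubstituted alkenes, and the L-series ketone gives the (S,S)-epoxide, which fixes Cc directly and Cb after one inversion, while the ester and the terminal epoxide tolerate pH 10.5 at 0 °C.

Step 8
Reactants: 16 ethyl 3-[(2S,3S)-2-methyl-3-{2-[(2R)-2-methyloxiran-2-yl]ethyl}oxiran-2-yl]propanoate; 17 1,3-dithiane; 6 3-[(E)-5-bromo-4-methylpent-3-en-1-yl]furan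
Product: 24 2-[(E)-5-(furan-3-yl)-2-methylpent-2-en-1-yl]-2-{[(2R,5R)-2-methyl-5-[(2S)-2-methyl-5-oxooxolan-2-yl]oxolan-2-yl]methyl}-1,3-dithiane, via potassium carboxylate 18 (not isolated), via lithiodithiane 19 (not isolated), via epoxy alkoxide 20 (not isolated), via oxolane alkoxide 21 (not isolated), via lithiated oxolane dithiane 22 (not isolated), via hydroxy acid 23 (not isolated)
Conditions: 16, KOSiMe3 (1.05 eq), THF, 23 °C, then evaporate; 17 (0.95 eq), n-BuLi, THF, −30 °C; add 18 in THF/HMPA (10:1), −78 → 40 °C; then t-BuLi (1.1 eq), −78 °C, 10 min; 6 (1.2 eq), −78 → −30 °C; 1 M HCl to pH 2, then CSA (cat.), CH2Cl2, 23 °C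
Reagents that add atoms: potassium trimethylsilanolate C[Si](C)(C)[O-].[K+]
Why: Proposed new method: the ester is first masked as its carboxylate so that it is inert to carbanions; the dithiane carbanion (a masked carbonyl carbon, normally electrophilic) then opens the unhindered CH2 of the 2,2-disubstituted epoxide without touching Ca, the freed tertiary alkoxide opens the trisubstituted epoxide 5-exo at Cb with inversion (Cb becomes R, Cc keeps S), relithiation of the dithiane C–H and SN2 attack on allylic bromide 6 make the second C–C bond with the furan arriving only as an electrophile, and acidification closes the γ-lactone; the closest known chemistry is Corey–Seebach dithiane alkylation in one-flask linchpin couplings with epoxides and alkyl halides, together with base-mediated 5-exo epoxy alcohol cyclisation.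

Step 9
Reactants: 24 2-[(E)-5-(furan-3-yl)-2-methylpent-2-en-1-yl]-2-{[(2R,5R)-2-methyl-5-[(2S)-2-methyl-5-oxooxolan-2-yl]oxolan-2-yl]methyl}-1,3-dithiane
Product: 25 (5S)-5-{(2R,5R)-5-[(4E)-7-(furan-3-yl)-4-methyl-2-oxohept-4-en-1-yl]-5-methyloxolan-2-yl}-5-methyloxolan-2-one
Conditions: MeI (excess), CaCO3, MeCN/H2O (9:1), 45 °C
Reagents that add atoms: water O
Why: Alkylative dithiane hydrolysis (S-methylation, then hydrolysis of the thionium ion) is neutral and non-oxidising, so the furan, the β,γ-unsaturated ketone (no conjugation), the β-alkoxy ketone (no retro-oxa-Michael), the lactone and all three stereocentres are untouched.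

**Compound list**
1 | furan-3-ylmethanol | OCc1ccoc1 | starting material
2 | 3-(chloromethyl)furan | ClCc1ccoc1 | intermediate
3 | 2-methyl-2-vinyloxirane (racemic) | CC1(C=C)CO1 | starting material
4 | (furan-3-ylmethyl)magnesium chloride | Cl[Mg]Cc1ccoc1 | intermediate
5 | (E)-5-(furan-3-yl)-2-methylpent-2-en-1-ol | C/C(=C\CCc1ccoc1)CO | intermediate
6 | 3-[(E)-5-bromo-4-methylpent-3-en-1-yl]furan | C/C(=C\CCc1ccoc1)CBr | intermediate
7 | 2-(2-bromoethyl)-2-methyl-1,3-dioxolane | CC1(CCBr)OCCO1 | starting material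
8 | methacrolein (2-methylprop-2-enal) | CC(=C)C=O | starting material
9 | [2-(2-methyl-1,3-dioxolan-2-yl)ethyl]magnesium bromide | CC1(CC[Mg]Br)OCCO1 | intermediate
10 | rac-2-methyl-5-(2-methyl-1,3-dioxolan-2-yl)pent-1-en-3-ol | CC(=C)C(O)CCC1(C)OCCO1 | intermediate
11 | triethyl orthoacetate | CCOC(C)(OCC)OCC | starting material
12 | 2-{3-[(1-ethoxyethenyl)oxy]-4-methylpent-4-en-1-yl}-2-methyl-1,3-dioxolane (racemic mixed ketene acetal) | C=C(OCC)OC(CCC1(C)OCCO1)C(C)=C | intermediate
13 | ethyl (E)-4-methyl-7-(2-methyl-1,3-dioxolan-2-yl)hept-4-enoate | CCOC(=O)CC/C(C)=C/CCC1(C)OCCO1 | intermediate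
14 | ethyl (E)-4-methyl-8-oxonon-4-enoate | CCOC(=O)CC/C(C)=C/CCC(C)=O | intermediate
15 | ethyl (E)-4-methyl-7-[(2R)-2-methyloxiran-2-yl]hept-4-enoate | CCOC(=O)CC/C(C)=C/CC[C@]1(C)CO1 | intermediate
16 | ethyl 3-[(2S,3S)-2-methyl-3-{2-[(2R)-2-methyloxiran-2-yl]ethyl}oxiran-2-yl]propanoate | CCOC(=O)CC[C@]1(C)O[C@H]1CC[C@]2(C)CO2 | intermediate
17 | 1,3-dithiane | C1CSCSC1 | starting material
18 | potassium 3-[(2S,3S)-2-methyl-3-{2-[(2R)-2-methyloxiran-2-yl]ethyl}oxiran-2-yl]propanoate | [K+].[O-]C(=O)CC[C@]1(C)O[C@H]1CC[C@]2(C)CO2 | intermediate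
19 | 2-lithio-1,3-dithiane | [Li]C1SCCCS1 | intermediate
20 | lithium potassium 3-[(2S,3S)-3-{(3R)-4-(1,3-dithian-2-yl)-3-methyl-3-oxidobutyl}-2-methyloxiran-2-yl]propanoate | [Li+].[K+].[O-]C(=O)CC[C@]1(C)O[C@H]1CC[C@@](C)([O-])CC2SCCCS2 | intermediate
21 | lithium potassium (4S)-4-[(2R,5R)-5-(1,3-dithian-2-ylmethyl)-5-methyloxolan-2-yl]-4-oxidopentanoate | S1CCCSC1C[C@@]2(C)CC[C@H]([C@@](C)([O-])CCC(=O)[O-])O2.[Li+].[K+] | intermediate
22 | lithium potassium (4S)-4-{(2R,5R)-5-[(2-lithio-1,3-dithian-2-yl)methyl]-5-methyloxolan-2-yl}-4-oxidopentanoate | [Li]C1(SCCCS1)C[C@@]2(C)CC[C@H]([C@@](C)([O-])CCC(=O)[O-])O2.[Li+].[K+] | intermediate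
23 | (4S)-4-[(2R,5R)-5-({2-[(E)-5-(furan-3-yl)-2-methylpent-2-en-1-yl]-1,3-dithian-2-yl}methyl)-5-methyloxolan-2-yl]-4-hydroxypentanoic acid | C/C(=C\CCc1ccoc1)CC1(C[C@@]2(C)CC[C@H]([C@@](C)(O)CCC(=O)O)O2)SCCCS1 | intermediate
24 | 2-[(E)-5-(furan-3-yl)-2-methylpent-2-en-1-yl]-2-{[(2R,5R)-2-methyl-5-[(2S)-2-methyl-5-oxooxolan-2-yl]oxolan-2-yl]methyl}-1,3-dithiane | C/C(=C\CCc1ccoc1)CC1(C[C@@]2(C)CC[C@H]([C@]3(C)CCC(=O)O3)O2)SCCCS1 | intermediate
25 | (5S)-5-{(2R,5R)-5-[(4E)-7-(furan-3-yl)-4-methyl-2-oxohept-4-en-1-yl]-5-methyloxolan-2-yl}-5-methyloxolan-2-one | C/C(=C\CCc1ccoc1)CC(=O)C[C@@]1(C)CC[C@H]([C@]2(C)CCC(=O)O2)O1 | target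

**Count**
Total steps: 9. Longest linear sequence: 6 (steps 4 to 9, from 7 and 8); the furan branch is steps 1 to 3 and joins at step 8. Minor diastereomers arising from imperfect enantioselectivity in steps 6 and 7 are removed by chromatography at 16 or 24.

**Steps most likely to fail, with fallbacks**

Step 8. The risks are relithiation of a dithiane C–H in a polyanion next to a carboxylate, and slow opening of the trisubstituted epoxide by the tertiary alkoxide before that relithiation. Fallback: reverse the order of the two alkylations so that no polyanion has to be relithiated. Setting out from 6, lithiodithiane 19 is alkylated with 6 alone (THF, −78 → −20 °C) and the product 2-[(E)-5-(furan-3-yl)-2-methylpent-2-en-1-yl]-1,3-dithiane F1 is isolated. It is deprotonated with t-BuLi in THF/HMPA at −78 °C for 5 min to 2-lithio-2-[(E)-5-(furan-3-yl)-2-methylpent-2-en-1-yl]-1,3-dithiane F2, and carboxylate 18 is added. The ring-opened salt lithium potassium 3-[(2S,3S)-3-{(3R)-4-[2-((E)-5-(furan-3-yl)-2-methylpent-2-en-1-yl)-1,3-dithian-2-yl]-3-methyl-3-oxidobutyl}-2-methyloxiran-2-yl]propanoate F3 closes the oxolane on warming, or under CSA in CH2Cl2 after an acidic quench. This gives hydroxy acid 23 and then 24, where the route is rejoined. The price is a short kinetic deprotonation in the presence of the furan and a more hindered epoxide opening.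

Step 6. The risks are the enantioselectivity of ylide transfer to a functionalised dialkyl ketone and the facial sense of the catalyst. Fallback: set Ca by kinetic resolution instead. Setting out from 14, the uncatalysed Corey–Chaykovsky reaction (Me3S(O)I, NaH, DMSO) gives racemic ethyl (E)-4-methyl-7-(2-methyloxiran-2-yl)hept-4-enoate F4. Ring opening of its (S) enantiomer with Me3SiN3 (0.55 eq) under the chiral (salen)CrN3 catalyst gives ethyl (4E,7S)-8-azido-4,7-dimethyl-7-[(trimethylsilyl)oxy]oct-4-enoate F5, which is separated. The unreacted (R)-epoxide is 15 (at most 50 %), where the route is rejoined.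

Step 2. The risks are an E/Z ratio that is hard to upgrade and side reactions of the furylmethyl Grignard reagent. Fallback: take the alkene geometry from a selective allylic oxidation instead of from the SN2' step. Setting out from 2, through Grignard 4, Li2CuCl4-catalysed coupling with 1-chloro-3-methylbut-2-ene (THF, 0 °C) gives 3-(4-methylpent-3-en-1-yl)furan F6 (perillene). SeO2 (cat.) with t-BuOOH in CH2Cl2 then hydroxylates only the methyl group trans to the chain (ene reaction, then [2,3] shift); any enal formed is reduced back with NaBH4. This gives 5, where the route is rejoined.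

**Further compounds**
F1 | step 8 | 2-[(E)-5-(furan-3-yl)-2-methylpent-2-en-1-yl]-1,3-dithiane | C/C(=C\CCc1ccoc1)CC1SCCCS1
F2 | step 8 | 2-lithio-2-[(E)-5-(furan-3-yl)-2-methylpent-2-en-1-yl]-1,3-dithiane | [Li]C1(C/C(C)=C/CCc2ccoc2)SCCCS1
F3 | step 8 | lithium potassium 3-[(2S,3S)-3-{(3R)-4-[2-((E)-5-(furan-3-yl)-2-methylpent-2-en-1-yl)-1,3-dithian-2-yl]-3-methyl-3-oxidobutyl}-2-methyloxiran-2-yl]propanoate | C/C(=C\CCc1ccoc1)CC1(SCCCS1)C[C@](C)([O-])CC[C@@H]2O[C@@]2(C)CCC(=O)[O-].[Li+].[K+]
F4 | step 6 | ethyl (E)-4-methyl-7-(2-methyloxiran-2-yl)hept-4-enoate (racemic) | CCOC(=O)CC/C(C)=C/CCC1(C)CO1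
F5 | step 6 | ethyl (4E,7S)-8-azido-4,7-dimethyl-7-[(trimethylsilyl)oxy]oct-4-enoate | CCOC(=O)CC/C(C)=C/CC[C@@](C)(CN=[N+]=[N-])O[Si](C)(C)C
F6 | step 2 | 3-(4-methylpent-3-en-1-yl)furan | CC(C)=CCCc1ccoc1
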